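## Retrosynthetic overview
1. Target 19 comes from global O-demethylation of the permethyl tetramer 18. Each of its three trans-2,3-diaryl-dihydrobenzofurans (DHBs) comes from an α-aryl-α-(2-hydroxyaryl) ketone by ketone reduction and acid cyclodehydration. C3 fixes C2 (trans) under thermodynamic control.
2. Each C3 centre is set by a new enantioselective NHC umpolung: 4-methoxybenzaldehyde adds to a diaryl o-quinone methide (o-QM) released from a benzhydryl sulfone. The outer DHB rings (A and C) share one handedness and the central ring (B) has the opposite one in the target SMILES. So rings A and C are made first with one catalyst enantiomer, and ring B last with the other, its phenol masked as an allyl ether until then.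
3. The tetra-aryl tris-benzhydrol backbone is built by iterative ArMgBr/ArLi additions to 2-bromo-6-alkoxy-4-methoxybenzaldehydes, with Br as the latent nucleophile. The styryl group is installed early by a Heck reaction.
4. Ring order: backbone first, then DHB1 and DHB3 together, then DHB2.

Assumptions:
- Vilsmeier formylation of 1 occurs at C2, ortho to Br.
- The (aminoindanol-derived) triazolium enantiomer that gives the C3 sense drawn in 14 is found empirically. Its mirror image gives the sense in 17.
- Sulfone and carbinol carbons in 9–12 are left undefined because they are erased in Step 10.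

## Route

**Step 1**
Reactants: 1, 1-bromo-3,5-dimethoxybenzene
Product: 2, 2-bromo-4,6-dimethoxybenzaldehyde
Conditions: POCl3, DMF, 0 °C → 70 °C
Reagents that add atoms: DMF, CN(C)C=O
Why: Vilsmeier–Haack formylation at the activated site ortho to Br and OMe and para to the other OMe, avoiding the site flanked by two OMe groups.

**Step 2**
Reactants: 2
Product: 3, 2-bromo-6-hydroxy-4-methoxybenzaldehyde
Conditions: BCl3 (1.1 equiv), CH2Cl2, −78 → 0 °C
Reagents that add atoms: none
Why: Chelation-directed (B–O···C=O) cleavage of the OMe ortho to CHO; the para OMe is untouched.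

**Step 3**
Reactants: 3
Product: 4, 2-bromo-4-methoxy-6-(methoxymethoxy)benzaldehyde
Conditions: MOMCl, i-Pr2NEt, CH2Cl2, 0 °C → rt
Reagents that add atoms: MOMCl, ClCOC
Why: MOM protection of the phenol. MOM survives organometallics and does not migrate to the neighbouring benzylic alkoxide later, unlike silyl ethers.

**Step 4**
Reactants: 3
Product: 5, 6-(allyloxy)-2-bromo-4-methoxybenzaldehyde
Conditions: allyl bromide, K2CO3, DMF, rt
Reagents that add atoms: allyl bromide, C=CCBr
Why: Williamson etherification. The allyl group survives TFA and organolithiums and is removed later by Pd(0), which is what masks ring B.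

**Step 5**
Reactants: 4; 6, 4-methoxystyrene
Product: 7, 4-methoxy-6-(MOMO)-2-[(E)-4-methoxystyryl]benzaldehyde (ring A aldehyde)
Conditions: Pd(OAc)2 (5 mol%), P(o-tol)3, Et3N, DMF, 100 °C
Reagents that add atoms: none
Why: Mizoroki–Heck coupling gives the E-stilbene; the CHO and MOM groups are tolerated.

**Step 6**
Reactants: 8, 3,5-dimethoxyphenylmagnesium bromide; 4
Product: 9, (2-bromo-4-methoxy-6-MOMO-phenyl)(3,5-dimethoxyphenyl)methanol (racemic)
Conditions: THF, −78 → 0 °C; aq. NH4Cl
Reagents that add atoms: none
Why: Grignard 1,2-addition to the aldehyde forms the L3 benzhydrol. The carbinol stereochemistry is irrelevant because it is erased in Step 9.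

**Step 7**
Reactants: 9; 5
Product: 10, bis-benzhydrol (rings D–C–B; ring B keeps Br and O-allyl)
Conditions: t-BuLi (3.3 equiv), THF, −78 °C, 20 min; then 5, −78 °C
Reagents that add atoms: none
Why: The first equivalent of t-BuLi forms the alkoxide; Br–Li exchange then gives an aryllithium that adds to aldehyde 5 (L2 link).

**Step 8**
Reactants: 10; 7
Product: 11, tris-benzhydrol (rings D–C–B–A)
Conditions: t-BuLi (4.5 equiv), THF, −78 °C; then 7, −78 °C → 0 °C
Reagents that add atoms: none
Why: The same Br–Li exchange and addition sequence forms the L1 link, completing the tetra-aryl backbone.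

**Step 9**
Reactants: 11
Product: 12, tris(p-tolylsulfonyl) backbone with free phenols on rings A and C; ring B stays O-allyl
Conditions: p-TolSO2Na (8 equiv), TFA, MeCN/CH2Cl2, 0 °C → rt
Reagents that add atoms: sodium p-toluenesulfinate, Cc1ccc(cc1)S(=O)[O-].[Na+]
Why: Acid removes both MOM groups and ionizes the electron-rich benzhydrols to o-hydroxyaryl-stabilized cations. Sulfinate traps them as benzhydryl sulfones, the standard o-QM precursors.

**Step 10**
Reactants: 12; 13, 4-methoxybenzaldehyde
Product: 14, bis-ketone at L1 and L3 (two new C3 stereocentres); the L2 sulfone is untouched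
Conditions: chiral aminoindanol-derived N-mesityl triazolium salt (30 mol%), Cs2CO3 (3 equiv), 13 (8 equiv), THF, 25 °C, 48 h
Reagents that add atoms: none
Why: Proposed new method: base unmasks the phenoxides on rings A and C and expels sulfinate by E1cB to give two diaryl o-QMs. The NHC and 13 form a Breslow acyl-anion equivalent, which adds 1,4 to the o-QM carbon from the face the chiral triazolium shields, setting C3 and releasing the NHC. The closest known reactions are NHC-catalysed umpolung 1,6-additions of aldehydes to p-QMs and benzoin/Stetter chemistry. The new features are diaryl o-QMs from hindered, electron-rich polyaryl sulfones, the resulting diarylmethine stereocentres, and two o-QMs in one pot. The L2 sulfone cannot ionize because its phenol is allylated.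

**Step 11**
Reactants: 14
Product: 15, bis-DHB (rings A and C fused), ring B O-allyl with the L2 sulfone retained
Conditions: (i) NaBH4, MeOH/THF, 0 °C; (ii) after aqueous work-up, p-TsOH·H2O (0.2 equiv), CH2Cl2, 0 °C → rt
Reagents that add atoms: none
Why: NaBH4 reduces the ketones to carbinols, and the C2 epimers are irrelevant. Acid ionizes the p-anisyl carbinol and the ortho phenol closes the ring by SN1 etherification. The reversible closure gives the trans-2,3-diaryl DHB as in the target, and C3 is not touched.

**Step 12**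
Reactants: 15
Product: 16, free phenol at ring B (allyl removed)
Conditions: Pd(PPh3)4 (5 mol%), PhSiH3 (3 equiv), CH2Cl2, 25 °C
Reagents that add atoms: none
Why: Tsuji–Trost deallylation under neutral conditions, with a hydrosilane as the allyl scavenger so that no nucleophile or base is present to trap an o-QM. The stilbene, sulfone and DHBs are inert.

**Step 13**
Reactants: 16; 13
Product: 17, ketone at L2 (third C3 stereocentre, opposite ring-frame handedness)
Conditions: enantiomeric triazolium salt (30 mol%), Cs2CO3 (1.5 equiv), 13 (4 equiv), THF, 25 → 40 °C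
Reagents that add atoms: none
Why: Proposed new method: the same NHC umpolung as Step 10. The ring B phenoxide expels sulfinate to give the o-QM. The opposite-handed catalyst dictates the face, so the central DHB gets the configuration in the target SMILES despite the two flanking stereocentres.

**Step 14**
Reactants: 17
Product: 18, permethyl tetramer
Conditions: (i) NaBH4, MeOH/THF, 0 °C; (ii) p-TsOH·H2O (0.2 equiv), CH2Cl2, 0 °C → rt
Reagents that add atoms: none
Why: Same reduction and SN1 dehydrative cyclization as Step 11, giving the third trans-DHB and completing all six stereocentres.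

**Step 15**
Reactants: 18
Product: 19, Miyabenol A (target)
Conditions: BBr3 (30 equiv), CH2Cl2, −78 → 0 °C, 4 h; MeOH quench
Reagents that add atoms: none
Why: Global cleavage of the nine aryl methyl ethers. The E-stilbene and the DHB ethers are expected to survive, as in permethylated resveratrol oligomers.

## Compound list

| No. | Name | SMILES | Role |
|---|---|---|---|
| 1 | 1-bromo-3,5-dimethoxybenzene | COc1cc(Br)cc(OC)c1 | starting material |
| 2 | 2-bromo-4,6-dimethoxybenzaldehyde | O=Cc1c(Br)cc(OC)cc1OC | intermediate |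
| 3 | 2-bromo-6-hydroxy-4-methoxybenzaldehyde | O=Cc1c(Br)cc(OC)cc1O | intermediate |
| 4 | 2-bromo-4-methoxy-6-(methoxymethoxy)benzaldehyde | O=Cc1c(Br)cc(OC)cc1OCOC | intermediate |
| 5 | 6-(allyloxy)-2-bromo-4-methoxybenzaldehyde | O=Cc1c(Br)cc(OC)cc1OCC=C | intermediate |
| 6 | 4-methoxystyrene | C=Cc1ccc(OC)cc1 | starting material |
| 7 | 4-methoxy-6-(MOMO)-2-[(E)-4-methoxystyryl]benzaldehyde | O=Cc1c(OCOC)cc(OC)cc1/C=C/c1ccc(OC)cc1 | intermediate |
| 8 | 3,5-dimethoxyphenylmagnesium bromide | COc1cc(OC)cc(c1)[Mg]Br | starting material |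
| 9 | (2-bromo-4-methoxy-6-MOMO-phenyl)(3,5-dimethoxyphenyl)methanol | COc1cc(OC)cc(c1)C(O)c1c(Br)cc(OC)cc1OCOC | intermediate |
| 10 | bis-benzhydrol (D–C–B) | COc1cc(OC)cc(c1)C(O)c1c(C(O)c2c(OCC=C)cc(OC)cc2Br)cc(OC)cc1OCOC | intermediate |
| 11 | tris-benzhydrol (D–C–B–A) | COc1cc(OC)cc(c1)C(O)c1c(C(O)c2c(OCC=C)cc(OC)cc2C(O)c2c(OCOC)cc(OC)cc2/C=C/c2ccc(OC)cc2)cc(OC)cc1OCOC | intermediate |
| 12 | tris-sulfone, free phenols on rings A and C | COc1cc(OC)cc(c1)C(S(=O)(=O)c1ccc(C)cc1)c1c(C(S(=O)(=O)c2ccc(C)cc2)c2c(OCC=C)cc(OC)cc2C(S(=O)(=O)c2ccc(C)cc2)c2c(O)cc(OC)cc2/C=C/c2ccc(OC)cc2)cc(OC)cc1O | intermediate |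
| 13 | 4-methoxybenzaldehyde | COc1ccc(C=O)cc1 | starting material |
| 14 | bis-ketone (L1, L3), L2 sulfone retained | COc1ccc(/C=C/c2cc(OC)cc(O)c2[C@@H](c2cc(OC)cc(OCC=C)c2C(S(=O)(=O)c2ccc(C)cc2)c2cc(OC)cc(O)c2[C@@H](c2cc(OC)cc(OC)c2)C(=O)c2ccc(OC)cc2)C(=O)c2ccc(OC)cc2)cc1 | intermediate |
| 15 | bis-DHB with O-allyl and L2 sulfone | COc1ccc(/C=C/c2cc(OC)cc3c2[C@@H](c2cc(OC)cc(OCC=C)c2C(S(=O)(=O)c2ccc(C)cc2)c2cc(OC)cc4c2[C@@H](c2cc(OC)cc(OC)c2)[C@H](c2ccc(OC)cc2)O4)[C@H](c2ccc(OC)cc2)O3)cc1 | intermediate |
| 16 | phenol-sulfone | COc1ccc(/C=C/c2cc(OC)cc3c2[C@@H](c2cc(OC)cc(O)c2C(S(=O)(=O)c2ccc(C)cc2)c2cc(OC)cc4c2[C@@H](c2cc(OC)cc(OC)c2)[C@H](c2ccc(OC)cc2)O4)[C@H](c2ccc(OC)cc2)O3)cc1 | intermediate |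
| 17 | L2 ketone | COc1ccc(/C=C/c2cc(OC)cc3c2[C@@H](c2cc(OC)cc(O)c2[C@H](c2cc(OC)cc4c2[C@@H](c2cc(OC)cc(OC)c2)[C@H](c2ccc(OC)cc2)O4)C(=O)c2ccc(OC)cc2)[C@H](c2ccc(OC)cc2)O3)cc1 | intermediate |
| 18 | permethyl Miyabenol A | COc1ccc(/C=C/c2cc(OC)cc3c2[C@@H](c2cc(OC)cc4c2[C@H](c2cc(OC)cc5c2[C@@H](c2cc(OC)cc(OC)c2)[C@H](c2ccc(OC)cc2)O5)[C@@H](c2ccc(OC)cc2)O4)[C@H](c2ccc(OC)cc2)O3)cc1 | intermediate |
| 19 | Miyabenol A | Oc1ccc(/C=C/c2cc(O)cc3c2[C@@H](c2cc(O)cc4c2[C@H](c2cc(O)cc5c2[C@@H](c2cc(O)cc(O)c2)[C@H](c2ccc(O)cc2)O5)[C@@H](c2ccc(O)cc2)O4)[C@H](c2ccc(O)cc2)O3)cc1 | target |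

## Summary
Total steps: 15. Longest linear sequence: 13 steps (1 → 2 → 3 → 4 → 9 → 10 → 11 → 12 → 13 → 14 → 15 → 18 → 19 in compound terms, i.e. Steps 1, 2, 3, 6, 7, 8, 9, 10, 11, 12, 13, 14, 15).

Three steps most likely to fail:
1. **Steps 10/13 (proposed new NHC umpolung addition to hindered diaryl o-QMs).** Risks are low yield, low ee, and enolization of the α,α-diaryl ketone. Fallback: run the addition with an achiral triazolium or thiazolium catalyst to give racemic ketones, then resolve the stereoisomers by preparative chiral-phase HPLC at the permethyl stage 18.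
2. **Step 8 (hindered t-BuLi exchange and addition with two alkoxides, to a 2,6-disubstituted aldehyde).** Fallback: couple two pre-built benzhydrol halves (A–B and C–D) in a single ArLi/aldehyde step, with the carbinols held as MOM ethers.
3. **Step 14 (SN1 cyclization at the most crowded centre).** Risks are a 1,2-hydride shift to the diaryl cation, loss of C3 configuration, and cis/trans mixtures. Fallback: separate the carbinol diastereomers and close each by Mitsunobu SN2 (DIAD/PPh3), which is stereospecific.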